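## The problem

Target **21** is a trans-fused bicyclo[5.3.0]decene (a daucane-type hydroazulene) in which a cyclopentane (C1–C5) and a cycloheptene (C5–C10 plus C1) share the C1–C5 bond; in the skeleton numbering used throughout, C1 is the methyl-bearing quaternary fusion carbon, C2 and C6 carry the angelates, C4 is the isopropyl carbinol, C5 is the fusion methine and C8 carries the ring methyl. Five stereocentres (1R,2S,4R,5S,6S) must be set, among them an all-carbon quaternary centre at C1 and a tertiary alcohol at C4. If the face of the C4 hydroxyl is called the lower face, the C1 methyl lies on it, whereas the isopropyl group, H5 and both ester oxygens lie on the upper face. The three oxygens are 1,3-related around C4 and the C4 hydroxyl is anti to both ester oxygens, so C4 is the natural relay: its hydroxyl can deliver hydride to ketones at C2 and C6 and fix both secondary carbinols. A substituent at C2, next to C1, is the group best placed to steer formation of the quaternary centre. Three features are fragile: the angelates isomerise to tiglates under nucleophilic or basic catalysis, every β-hydroxy carbonyl intermediate can undergo retro-aldol cleavage or dehydration, and the C8=C9 alkene is β,γ to any C6 carbonyl and moves into conjugation under equilibrating conditions. The enabling feature is that C7–C8(CH3)=C9–C10, lying between oxygenated C6 and quaternary C1, is an intact isoprene unit. With the C6 oxygen written as an enol ether, the seven-membered ring is a cyclohepta-1,4-diene (C5=C6, C8=C9), the product pattern of a divinylcyclopropane rearrangement and hence of a (4+3) union of the three-carbon unit C1=C5–C6 with isoprene.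

## Retrosynthesis

**Ester bonds.** Both acyl C–O bonds are cut first: **21** comes from triol **19** and two equivalents of angelic acid **20**. Doing this last keeps the Z-enoates away from every acidic, basic or reducing step; carrying one ester through the reductions would only add steps. The tertiary C4 hydroxyl needs no protection. The forward reaction must acylate two hindered secondary alcohols without a nucleophilic catalyst.

**C2–H and C6–H bonds.** Triol **19** goes back to hydroxy diketone **18**, in which both carbonyls are β to the C4 hydroxyl, so one directed reduction sets both carbinols. For C6 there is no choice, because the ring-forming step delivers C6 at the ketone oxidation level. For C2 the oxidation–reduction detour is the price of using the opposite C2 configuration as a control element earlier; invertive substitution at this neopentyl carbinol is not realistic. **18** comes from keto diol **17** by oxidation of its only secondary alcohol, and **17** from bis-silyl ether **16**.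

**C5–H bond.** Ketone **16** is traced to methyl enol ether **15**. The forward hydrolysis must protonate C5 on the upper face under kinetic control, because any equilibration of the β,γ-unsaturated ketone would also move the C8=C9 alkene. For this reason both silyl ethers stay on until after this step: together with the angular methyl they place three substituents on the lower face.

**C6–C7 and C1–C10 (key disconnection).** **15** is a cyclohepta-1,4-diene with oxygen at C6. Cutting C1–C10 and C6–C7, with cyclopropane **14** as the intermediate that also holds a C6–C8 bond, gives carbene complex **12** and isoprene **13**. Against cuts at C5–C6/C1–C10 (addition–alkylation on a cyclopentenone) or C1–C5 (ring contraction), this cut removes the whole seven-membered ring and the quaternary centre in one step. It leaves a monocyclic cyclopentene with two stereocentres and a commodity diene. The forward step must attack the methyl-bearing alkene of isoprene, place the two alkenyl groups cis on the cyclopropane, and bond C10 to the upper face of C1. For the last point the C2 oxygen is deliberately placed on the same face as the C4 oxygen.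

**C5–C6 bond.** **12** is cut between ring and carbene carbon: bromide **8** gives alkenyllithium **10**, which adds to a carbonyl ligand of **9**; acylchromate **11** is then O-methylated. This is the standard route to alkoxycarbene complexes. It asks only for halogen–lithium exchange next to a tertiary silyl ether, where β-elimination is impossible in a five-membered ring.

**C4–isopropyl bond.** **8** is the silyl ether of carbinol **7**, which comes from bromoenone **5** and isopropylmagnesium chloride **6**. The addition must be 1,2, free of reduction and enolisation, and anti to the C2 silyloxy group, which gives the required cis-1,3-dioxygen pattern. Bromine is introduced before the addition because an enone α-carbon can be brominated by addition–elimination, whereas the tertiary allylic alcohol could not be halogenated selectively.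

**C5–Br and C1–CH3 bonds.** **5** comes from enone **3** through dibromide **4**. **3** comes from commercial silyloxy enone **1** by conjugate methyl addition with silyl trapping (**2**) and re-oxidation. Buying the C2 stereocentre in **1** avoids a resolution. This single stereocentre controls C4 (step 4) and, through the two silyl ethers, C1 (step 7) and C5 (step 8), before it is erased and reset in steps 10 and 11.

## Roads not taken

Alternative 1: The cut is at C1–C2 and C4–C5, so the seven-membered ring is the starting point. 3,6-Dimethylcyclohepta-2,5-dien-1-one A1, accessible from an aromatic ether, would accept a vinyl-metal at C1 under Cu(OTf)2 with a chiral N-heterocyclic carbene ligand. The resulting C5 enolate would then be intercepted by isobutyraldehyde A2 to give aldol A3.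
- Merits: the quaternary centre is set by a catalyst and not by a relay; C6, C8 and the C8=C9 alkene are present from the start; no stoichiometric metal carbonyl is used. In these respects it is better than the chosen plan.
- Weak points: the five-membered ring is still open in A3, and closing C3–C4 means bonding the terminal vinyl carbon to the carbinol carbon in an endo mode. The C2 oxygen, the C4 tertiary alcohol and the trans fusion would all be set in or after that closure with little to guide them. The skipped alkene of A1 can also move into conjugation under the basic conditions of the coupling.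
- Comparison: the chosen plan has the complete, stereodefined cyclopentane before the annulation and relays C2 and C6 from C4. Its cost is a stoichiometric chromium reagent and a substrate-controlled quaternary centre.

Alternative 2: The cut is at C5–C6 and C1–C10 on a cyclopentanone. The β-carbon of (R)-4-(tert-butyldimethylsilyloxy)-2-methylcyclopent-2-en-1-one A4 would take up 2-lithio-1,3-dithiane A5 on the face opposite the silyloxy group. C-Alkylation of the enolate at C1 with Z-allylic bromide A6 would then give ketone A7.
- Merits: every bond formation is of a well-tried type. The trans C1/C5 relationship is set directly by anti alkylation, so there is no protonation at C5 to control and no β,γ-enone to protect. On this point it is more secure than the chosen plan.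
- Weak points: quaternisation of a fully substituted enolate in a one-pot addition–alkylation is the least reliable variant of that coupling. The seven-membered ring must still be closed by intramolecular dithiane alkylation, with entropy and SN2′ competition against it. C4 starts as a secondary silyloxy carbon and needs oxidation and isopropyl addition next to the ring fusion. Three kinds of protecting group must be handled.
- Comparison: the route would be clearly longer. The chosen plan closes the ring and sets C1 in one operation and installs the C4 carbinol at the outset.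

Alternative 3: The cyclopentane is made by ring contraction. Terpinen-4-ol A8 supplies C4 with its isopropyl and hydroxyl groups and the C1 methyl. Elaboration to 2-diazocyclohexanone A9 and photolysis in an alcohol solvent would shift C1 from C6 to C5 (Wolff rearrangement) and give ester A10.
- Merits: the tertiary carbinol is bought, the ring contraction is reliable, and the allyl group and ester are good handles for a later ring-closing metathesis. It avoids both the hindered organometallic addition and the carbene annulation, which are the least certain steps here.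
- Weak points: reaching A9 from A8 needs oxygenation at two ring carbons, a stereoselective allylation to make the quaternary carbon and a diazo transfer beside a fully substituted carbon. C7 and C8 still have to be attached before the seven-membered ring can close. C5 is again set by protonation, this time of a ketene-derived intermediate. The enantiomeric purity of the terpene would have to be checked.
- Comparison: the sequence would be substantially longer. The chosen plan offers brevity and one step that builds the whole seven-membered ring, at the price of a less certain key step.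

Key step: step 7

## Route

Assumption: (R)-4-(tert-butyldimethylsilyloxy)cyclopent-2-en-1-one (**1**) is taken as a purchasable enantiopure compound; bicyclic compounds are named with the skeleton numbering defined in the first section, not von Baeyer numbering (TBS = tert-butyldimethylsilyl, TES = triethylsilyl).

Step 1
Reactants: 1 (R)-4-(TBS-oxy)cyclopent-2-en-1-one
Product: 2 (1R,2R)-1-(TBS-oxy)-2-methyl-4-(trimethylsilyloxy)cyclopent-3-ene
Conditions: Me2CuLi (from MeLi and CuI), TMSCl, THF, −78 °C; Et3N, then aq. NaHCO3
Reagents that add atoms: lithium dimethylcuprate, [Li+].C[Cu-]C; chlorotrimethylsilane, C[Si](C)(C)Cl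
Why: Chlorosilane-accelerated cuprate conjugate addition anti to the silyloxy group with in situ O-silylation; trapping at −78 °C keeps the enolate from equilibrating to the side where it could expel silyloxide. The methyl-bearing stereocentre is temporary and disappears in step 2.

Step 2
Reactants: 2 (1R,2R)-1-(TBS-oxy)-2-methyl-4-(trimethylsilyloxy)cyclopent-3-ene
Product: 3 (R)-4-(TBS-oxy)-3-methylcyclopent-2-en-1-one
Conditions: Pd(OAc)2 (1.05 equiv), MeCN, rt
Reagents that add atoms: none
Why: Saegusa–Ito oxidation: the regiodefined silyl enol ether gives a palladium enolate that loses its only β-hydrogen, restoring the enone with the methyl group now on the β-carbon (C1). The neutral medium leaves the C2 stereocentre untouched.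

Step 3
Reactants: 3 (R)-4-(TBS-oxy)-3-methylcyclopent-2-en-1-one
Product: 5 (R)-2-bromo-4-(TBS-oxy)-3-methylcyclopent-2-en-1-one, via trans-dibromide 4 (not isolated)
Conditions: Br2, CH2Cl2, 0 °C; then Et3N, 0 °C to rt
Reagents that add atoms: bromine, BrBr
Why: Bromine adds across the enone double bond and triethylamine removes HBr by E1cB loss of the acidic α-hydrogen, the standard α-bromination of β-substituted cycloalkenones. C5 thereby receives the handle for lithiation.

Step 4
Reactants: 5 (R)-2-bromo-4-(TBS-oxy)-3-methylcyclopent-2-en-1-one; 6 isopropylmagnesium chloride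
Product: 7 (1R,4R)-2-bromo-4-(TBS-oxy)-3-methyl-1-(propan-2-yl)cyclopent-2-en-1-ol
Conditions: iPrMgCl, anhydrous CeCl3, THF, −78 °C
Reagents that add atoms: none
Why: Organocerium 1,2-addition: the cerium reagent is nucleophilic but weakly basic, which suppresses enolisation, β-hydride reduction and bromine–magnesium exchange. C4 is set by attack on the carbonyl face opposite the C2 silyloxy group, the usual course for 4-silyloxycyclopentenones, so the new hydroxyl is cis to the silyl ether.

Step 5
Reactants: 7 (1R,4R)-2-bromo-4-(TBS-oxy)-3-methyl-1-(propan-2-yl)cyclopent-2-en-1-ol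
Product: 8 triethylsilyl ether of 7
Conditions: TESOTf, 2,6-lutidine, CH2Cl2, −78 to 0 °C
Reagents that add atoms: triethylsilyl trifluoromethanesulfonate, CC[Si](CC)(CC)OS(=O)(=O)C(F)(F)F
Why: A silyl triflate with a hindered pyridine base silylates even tertiary alcohols. The triethylsilyl ether masks the hydroxyl during lithiation and adds a second bulky group to the lower face.

Step 6
Reactants: 8 triethylsilyl ether of 7; 9 chromium hexacarbonyl
Product: 12 pentacarbonyl[methoxy(cyclopentenyl)carbene]chromium complex, via alkenyllithium 10 (not isolated), via lithium acylchromate 11 (not isolated)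
Conditions: t-BuLi (2.1 equiv), Et2O, −78 °C; Cr(CO)6, −78 °C to rt; then Me3OBF4, CH2Cl2, 0 °C
Reagents that add atoms: trimethyloxonium tetrafluoroborate, C[O+](C)C.F[B-](F)(F)F
Why: Fischer synthesis of an alkoxycarbene complex: bromine–lithium exchange, addition of the alkenyllithium to a carbonyl ligand of Cr(CO)6, and O-methylation of the acylchromate by the oxonium salt. β-Elimination of the neighbouring silyloxide from 10 is excluded because it would require a cyclic allene in a five-membered ring.

Step 7
Reactants: 12 pentacarbonyl[methoxy(cyclopentenyl)carbene]chromium complex; 13 isoprene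
Product: 15 (1R,2R,4R)-2-(TBS-oxy)-4-(TES-oxy)-6-methoxy-1,8-dimethyl-4-(propan-2-yl)bicyclo[5.3.0]deca-5,8-diene, via cis-divinylcyclopropane 14 (not isolated)
Conditions: isoprene (20 equiv), BHT (cat.), 1,4-dioxane, sealed tube, 90 °C, then 120 °C
Reagents that add atoms: none
Why: On heating, 12 loses one CO and binds isoprene; the electrophilic carbene carbon C6 bonds to the CH2 terminus C7 of the more electron-rich 1,1-disubstituted double bond, and reductive elimination from the chromacyclobutane closes C6–C8 to give cyclopropane 14 with the vinyl group cis to the cyclopentenyl group. This cis-divinylcyclopropane then undergoes a Cope rearrangement through the boat transition state in which C1 and C10 lie over the three-membered ring: C6–C8 breaks, C1–C10 forms, and the C5=C6 enol ether and the C8=C9 alkene appear where the target needs them. The closest known reaction type is the (4+3) annulation of alkenyl(alkoxy)carbene complexes of chromium and molybdenum with 1,3-dienes by cyclopropanation and divinylcyclopropane rearrangement; making a quaternary carbon from a fully substituted alkene terminus should only raise the temperature of the second stage. The seven-membered ring is closed by the concerted [3,3] sigmatropic shift, a ring expansion of the cyclopropane and not a polar exo or endo cyclisation, and the cyclopropane ring is formed and consumed in the same flask. The only new stereocentre, C1, is fixed by the face of the cyclopentene on which C8 lies in 14: both silyl ethers (C2 and C4) occupy the lower face, so the Cr(CO)5 group and then C8 are expected on the upper face, and C10 arrives anti to the adjacent C2 silyloxy group. Three selectivities are needed: attack at the methyl-bearing alkene of isoprene, secured by its higher nucleophilicity towards an electrophilic carbene; the cis arrangement of the two alkenyl groups, which any trans isomer can reach at 120 °C by reversible homolysis of the donor-substituted C6–C8 bond; and the facial bias just described.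

Step 8
Reactants: 15 (1R,2R,4R)-2-(TBS-oxy)-4-(TES-oxy)-6-methoxy-1,8-dimethyl-4-(propan-2-yl)bicyclo[5.3.0]deca-5,8-diene
Product: 16 (1R,2R,4R,5R)-2-(TBS-oxy)-4-(TES-oxy)-1,8-dimethyl-4-(propan-2-yl)bicyclo[5.3.0]dec-8-en-6-one (trans-fused)
Conditions: oxalic acid, THF/H2O, 0 °C to rt
Reagents that add atoms: water, O
Why: Acid hydrolysis of an enol ether: rate-limiting protonation at C5, addition of water to the oxocarbenium ion and loss of methanol. C5 is set kinetically by protonation on the upper face, anti to the angular C1 methyl and to both silyl ethers, which gives the trans ring fusion; the weak acid should leave the silyl ethers and the β,γ-position of the C8=C9 alkene untouched.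

Step 9
Reactants: 16 (1R,2R,4R,5R)-2-(TBS-oxy)-4-(TES-oxy)-1,8-dimethyl-4-(propan-2-yl)bicyclo[5.3.0]dec-8-en-6-one
Product: 17 (1R,2R,4R,5R)-2,4-dihydroxy-1,8-dimethyl-4-(propan-2-yl)bicyclo[5.3.0]dec-8-en-6-one
Conditions: HF·pyridine, pyridine, THF, 0 °C to rt
Reagents that add atoms: none
Why: Fluoride cleavage of both silyl ethers with buffered HF·pyridine. The slightly acidic medium avoids the retro-aldol and alkene-migration pathways that a basic fluoride source could open in the β-hydroxy β,γ-unsaturated ketone.

Step 10
Reactants: 17 (1R,2R,4R,5R)-2,4-dihydroxy-1,8-dimethyl-4-(propan-2-yl)bicyclo[5.3.0]dec-8-en-6-one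
Product: 18 (1R,4R,5R)-4-hydroxy-1,8-dimethyl-4-(propan-2-yl)bicyclo[5.3.0]dec-8-ene-2,6-dione
Conditions: Dess–Martin periodinane, pyridine, CH2Cl2, 0 °C to rt
Reagents that add atoms: none
Why: Dess–Martin oxidation of the only secondary alcohol; the tertiary C4 hydroxyl cannot be oxidised, and pyridine buffering keeps the two β-hydroxy ketone units from dehydrating. The C2 stereocentre that served as control element is erased here.

Step 11
Reactants: 18 (1R,4R,5R)-4-hydroxy-1,8-dimethyl-4-(propan-2-yl)bicyclo[5.3.0]dec-8-ene-2,6-dione
Product: 19 (1R,2S,4R,5S,6S)-1,8-dimethyl-4-(propan-2-yl)bicyclo[5.3.0]dec-8-ene-2,4,6-triol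
Conditions: Me4NBH(OAc)3 (excess), MeCN/AcOH, −30 to 0 °C
Reagents that add atoms: none
Why: Evans–Saksena reduction: exchange of an acetate on boron for the C4 hydroxyl gives an alkoxyborohydride that delivers hydride intramolecularly, through six-membered transition states, to the lower face of both β-carbonyl groups; ketones without this anchor are not reduced by the reagent. C2 and C6 are thereby both set with their hydroxyls anti to the C4 hydroxyl.

Step 12
Reactants: 19 (1R,2S,4R,5S,6S)-1,8-dimethyl-4-(propan-2-yl)bicyclo[5.3.0]dec-8-ene-2,4,6-triol; 20 angelic acid (first equivalent)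
Product: 21 (1R,2S,4R,5S,6S)-4-hydroxy-1,8-dimethyl-4-(propan-2-yl)bicyclo[5.3.0]dec-8-ene-2,6-diyl bis[(2Z)-2-methylbut-2-enoate]
Conditions: 20 (2.6 equiv), 2,4,6-trichlorobenzoyl chloride (2.6 equiv), Et3N, toluene, rt; then 19, 75 °C
Reagents that add atoms: angelic acid (second equivalent of 20), C/C=C(/C)C(=O)O
Why: Mixed-anhydride (Yamaguchi-type) esterification run without a nucleophilic catalyst, the established way to transfer an angeloyl group with retention of the Z geometry. The C6 and C2 hydroxyls are acylated one after the other in the same flask, each by one molecule of the mixed anhydride, so two equivalents of 20 end up in 21. The tertiary C4 hydroxyl is too hindered to react.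

## Compound list

1 | (R)-4-(tert-butyldimethylsilyloxy)cyclopent-2-en-1-one | O=C1C=C[C@H](O[Si](C)(C)C(C)(C)C)C1 | starting material
2 | tert-butyl(dimethyl){[(1R,2R)-2-methyl-4-(trimethylsilyloxy)cyclopent-3-en-1-yl]oxy}silane (methyl trans to the TBS ether) | C[Si](C)(C)OC1=C[C@@H](C)[C@H](O[Si](C)(C)C(C)(C)C)C1 | intermediate
3 | (R)-4-(tert-butyldimethylsilyloxy)-3-methylcyclopent-2-en-1-one | O=C1C=C(C)[C@H](O[Si](C)(C)C(C)(C)C)C1 | intermediate
4 | (4R)-2,3-dibromo-4-(tert-butyldimethylsilyloxy)-3-methylcyclopentan-1-one (trans-dibromide, configuration at the two brominated carbons not controlled) | O=C1C(Br)C(C)(Br)[C@H](O[Si](C)(C)C(C)(C)C)C1 | intermediate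
5 | (R)-2-bromo-4-(tert-butyldimethylsilyloxy)-3-methylcyclopent-2-en-1-one | O=C1C(Br)=C(C)[C@H](O[Si](C)(C)C(C)(C)C)C1 | intermediate
6 | isopropylmagnesium chloride | CC(C)[Mg]Cl | starting material
7 | (1R,4R)-2-bromo-4-(tert-butyldimethylsilyloxy)-3-methyl-1-(propan-2-yl)cyclopent-2-en-1-ol (hydroxyl cis to the TBS ether) | BrC1=C(C)[C@H](O[Si](C)(C)C(C)(C)C)C[C@@]1(O)C(C)C | intermediate
8 | {[(1R,4R)-2-bromo-4-(tert-butyldimethylsilyloxy)-3-methyl-1-(propan-2-yl)cyclopent-2-en-1-yl]oxy}(triethyl)silane | BrC1=C(C)[C@H](O[Si](C)(C)C(C)(C)C)C[C@@]1(O[Si](CC)(CC)CC)C(C)C | intermediate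
9 | chromium hexacarbonyl, Cr(CO)6 | O=C=[Cr](=C=O)(=C=O)(=C=O)(=C=O)=C=O | starting material
10 | [(3R,5R)-3-(tert-butyldimethylsilyloxy)-2-methyl-5-(propan-2-yl)-5-(triethylsilyloxy)cyclopent-1-en-1-yl]lithium | [Li]C1=C(C)[C@H](O[Si](C)(C)C(C)(C)C)C[C@@]1(O[Si](CC)(CC)CC)C(C)C | intermediate
11 | lithium pentacarbonyl{[(3R,5R)-3-(tert-butyldimethylsilyloxy)-2-methyl-5-(propan-2-yl)-5-(triethylsilyloxy)cyclopent-1-en-1-yl]carbonyl}chromate | [Li+].[O-]C(=[Cr](=C=O)(=C=O)(=C=O)(=C=O)=C=O)C1=C(C)[C@H](O[Si](C)(C)C(C)(C)C)C[C@@]1(O[Si](CC)(CC)CC)C(C)C | intermediate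
12 | pentacarbonyl{methoxy[(3R,5R)-3-(tert-butyldimethylsilyloxy)-2-methyl-5-(propan-2-yl)-5-(triethylsilyloxy)cyclopent-1-en-1-yl]methylidene}chromium | COC(=[Cr](=C=O)(=C=O)(=C=O)(=C=O)=C=O)C1=C(C)[C@H](O[Si](C)(C)C(C)(C)C)C[C@@]1(O[Si](CC)(CC)CC)C(C)C | intermediate
13 | isoprene (2-methylbuta-1,3-diene) | C=CC(C)=C | starting material
14 | (3R,5R)-3-(tert-butyldimethylsilyloxy)-1-[(1S,2R)-2-ethenyl-1-methoxy-2-methylcyclopropyl]-2-methyl-5-(propan-2-yl)-5-(triethylsilyloxy)cyclopent-1-ene (vinyl cis to cyclopentenyl, cyclopropane on the upper face) | CO[C@@]2(C1=C(C)[C@H](O[Si](C)(C)C(C)(C)C)C[C@@]1(O[Si](CC)(CC)CC)C(C)C)C[C@]2(C)C=C | intermediate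
15 | (1R,2R,4R)-2-(tert-butyldimethylsilyloxy)-6-methoxy-1,8-dimethyl-4-(propan-2-yl)-4-(triethylsilyloxy)bicyclo[5.3.0]deca-5,8-diene (skeleton numbering) | COC=1CC(C)=CC[C@@]2(C)[C@H](O[Si](C)(C)C(C)(C)C)C[C@@](O[Si](CC)(CC)CC)(C(C)C)C12 | intermediate
16 | (1R,2R,4R,5R)-2-(tert-butyldimethylsilyloxy)-1,8-dimethyl-4-(propan-2-yl)-4-(triethylsilyloxy)bicyclo[5.3.0]dec-8-en-6-one (trans-fused, skeleton numbering) | O=C1CC(C)=CC[C@@]2(C)[C@H](O[Si](C)(C)C(C)(C)C)C[C@@](O[Si](CC)(CC)CC)(C(C)C)[C@H]12 | intermediate
17 | (1R,2R,4R,5R)-2,4-dihydroxy-1,8-dimethyl-4-(propan-2-yl)bicyclo[5.3.0]dec-8-en-6-one (skeleton numbering) | O=C1CC(C)=CC[C@@]2(C)[C@H](O)C[C@@](O)(C(C)C)[C@H]12 | intermediate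
18 | (1R,4R,5R)-4-hydroxy-1,8-dimethyl-4-(propan-2-yl)bicyclo[5.3.0]dec-8-ene-2,6-dione (skeleton numbering) | O=C1CC(C)=CC[C@@]2(C)C(=O)C[C@@](O)(C(C)C)[C@H]12 | intermediate
19 | (1R,2S,4R,5S,6S)-1,8-dimethyl-4-(propan-2-yl)bicyclo[5.3.0]dec-8-ene-2,4,6-triol (skeleton numbering) | O[C@H]1CC(C)=CC[C@@]2(C)[C@@H](O)C[C@@](O)(C(C)C)[C@H]12 | intermediate
20 | angelic acid, (2Z)-2-methylbut-2-enoic acid | C/C=C(/C)C(=O)O | starting material
21 | (1R,2S,4R,5S,6S)-4-hydroxy-1,8-dimethyl-4-(propan-2-yl)bicyclo[5.3.0]dec-8-ene-2,6-diyl bis[(2Z)-2-methylbut-2-enoate] (skeleton numbering; CNP0303897.1) | C/C=C(/C)C(=O)O[C@H]1CC(C)=CC[C@@]2(C)[C@@H](OC(=O)/C(C)=C\C)C[C@@](O)(C(C)C)[C@H]12 | target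

## Step count and least certain steps

Total: 12 steps. Longest linear sequence: 12 steps (1 to 21).

**Step 7 (key step).** Three things can go wrong. Carbene transfer may go to the unsubstituted double bond of isoprene, which would place the methyl at C9. Carbene transfer from the congested, twisted carbene may be slow and lose out to thermal decomposition. C10 may bond to the lower face of C1. The electronic preference for the 1,1-disubstituted alkene is opposed by its greater steric demand, and the facial bias rests on a vicinal silyloxy group against a 1,3-related isopropyl group. Fallback: from 12, use 2-(trimethylsilyloxy)buta-1,3-diene in place of isoprene. This diene is electron-rich, and its enol ether double bond should be attacked more readily and with unambiguous site selectivity. Cyclopropanation would give the silyloxy cis-divinylcyclopropane F1, which rearranges in the same flask to the C8 trimethylsilyl enol ether F2. Cleavage with MeLi gives the lithium enolate F3, and trapping with PhNTf2 gives the C8 enol triflate F4. Methylation with MeZnCl under Pd(PPh3)4 (zerovalent palladium) returns to 15.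

**Step 8.** Protonation on the lower face would give the cis ring fusion, and there is no safe way to correct it by simple base treatment, because the C8=C9 alkene would migrate first. The isopropyl group on the upper face partly offsets the three lower-face substituents. Fallback: from 15, if hydrolysis gives mainly the cis-fused C5-epimeric ketone F5, treat it with DBU so that alkene position and C5 both equilibrate to the conjugated trans-fused enone F6 (C7=C8), in which C6 lies anti to the isopropyl group. KOt-Bu in t-BuOH then forms the extended potassium dienolate F7, and a kinetic quench at C7 with aqueous acetic acid, the classical deconjugation, returns to 16.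

**Step 6.** Addition of the very hindered alkenyllithium to the carbonyl ligand may be incomplete, with protonation on work-up; the carbanion is flanked by a quaternary carbon and a substituted alkene carbon. Fallback: from 8, carboxylate alkenyllithium 10 with CO2 to give the cyclopentenecarboxylic acid F8. Convert it under neutral conditions with 1-chloro-N,N,2-trimethylprop-1-en-1-amine to the acid chloride F9. Acylate K2Cr(CO)5 (from Cr(CO)6 and C8K) to give the potassium acylchromate F10, and methylate with Me3OBF4 to return to 12.

**Step 11 (with step 10).** The doubly activated aldol 18 may dehydrate or cleave. The second reduction may also be steered by the newly formed upper-face hydroxyl and not by C4. Fallback: handle one carbonyl at a time. From 16, selective removal of the triethylsilyl group (PPTS, MeOH) gives the C4 hydroxy ketone F11. Directed reduction gives the C4,C6-diol F12. Mixed-anhydride angeloylation gives the C6 mono-angelate F13. HF·pyridine gives the C2 alcohol F14, and Dess–Martin oxidation gives the C2 ketone F15. A second directed reduction gives the C2 upper-face alcohol F16, and a second angeloylation returns to 21.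

**Step 12.** The Z-enoate may isomerise to the tiglate through reversible conjugate addition of amine or carboxylate at 75 °C, and acylation of the neopentyl C2 hydroxyl may be incomplete. Fallback: build the Z-alkenes on the substrate. From 19, esterify both secondary hydroxyls with 2-[bis(2,2,2-trifluoroethoxy)phosphoryl]propanoic acid (DCC, DMAP) to give the bis(phosphonopropanoate) F17. Still–Gennari olefination with acetaldehyde (KN(SiMe3)2, 18-crown-6, THF, −78 °C) then returns to 21.

## Further compounds

F1 | step 7 | (3R,5R)-3-(tert-butyldimethylsilyloxy)-1-[2-ethenyl-1-methoxy-2-(trimethylsilyloxy)cyclopropyl]-2-methyl-5-(propan-2-yl)-5-(triethylsilyloxy)cyclopent-1-ene (ethenyl cis to cyclopentenyl) | CO[C@@]2(C1=C(C)[C@H](O[Si](C)(C)C(C)(C)C)C[C@@]1(O[Si](CC)(CC)CC)C(C)C)C[C@]2(O[Si](C)(C)C)C=C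
F2 | step 7 | (1R,2R,4R)-2-(tert-butyldimethylsilyloxy)-6-methoxy-1-methyl-4-(propan-2-yl)-4-(triethylsilyloxy)-8-(trimethylsilyloxy)bicyclo[5.3.0]deca-5,8-diene | COC=1CC(O[Si](C)(C)C)=CC[C@@]2(C)[C@H](O[Si](C)(C)C(C)(C)C)C[C@@](O[Si](CC)(CC)CC)(C(C)C)C12
F3 | step 7 | lithium (1R,2R,4R)-2-(tert-butyldimethylsilyloxy)-6-methoxy-1-methyl-4-(propan-2-yl)-4-(triethylsilyloxy)bicyclo[5.3.0]deca-5,8-dien-8-olate | [Li+].COC=1CC([O-])=CC[C@@]2(C)[C@H](O[Si](C)(C)C(C)(C)C)C[C@@](O[Si](CC)(CC)CC)(C(C)C)C12
F4 | step 7 | (1R,2R,4R)-2-(tert-butyldimethylsilyloxy)-6-methoxy-1-methyl-4-(propan-2-yl)-4-(triethylsilyloxy)bicyclo[5.3.0]deca-5,8-dien-8-yl trifluoromethanesulfonate | COC=1CC(OS(=O)(=O)C(F)(F)F)=CC[C@@]2(C)[C@H](O[Si](C)(C)C(C)(C)C)C[C@@](O[Si](CC)(CC)CC)(C(C)C)C12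
F5 | step 8 | cis-fused C5 epimer of 16 | O=C1CC(C)=CC[C@@]2(C)[C@H](O[Si](C)(C)C(C)(C)C)C[C@@](O[Si](CC)(CC)CC)(C(C)C)[C@@H]12
F6 | step 8 | trans-fused conjugated enone, 2-(tert-butyldimethylsilyloxy)-1,8-dimethyl-4-(propan-2-yl)-4-(triethylsilyloxy)bicyclo[5.3.0]dec-7-en-6-one | O=C1C=C(C)CC[C@@]2(C)[C@H](O[Si](C)(C)C(C)(C)C)C[C@@](O[Si](CC)(CC)CC)(C(C)C)[C@H]12
F7 | step 8 | potassium 2-(tert-butyldimethylsilyloxy)-1,8-dimethyl-4-(propan-2-yl)-4-(triethylsilyloxy)bicyclo[5.3.0]deca-6,8-dien-6-olate (trans-fused) | [K+].[O-]C1=CC(C)=CC[C@@]2(C)[C@H](O[Si](C)(C)C(C)(C)C)C[C@@](O[Si](CC)(CC)CC)(C(C)C)[C@H]12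
F8 | step 6 | (3R,5R)-3-(tert-butyldimethylsilyloxy)-2-methyl-5-(propan-2-yl)-5-(triethylsilyloxy)cyclopent-1-ene-1-carboxylic acid | OC(=O)C1=C(C)[C@H](O[Si](C)(C)C(C)(C)C)C[C@@]1(O[Si](CC)(CC)CC)C(C)C
F9 | step 6 | (3R,5R)-3-(tert-butyldimethylsilyloxy)-2-methyl-5-(propan-2-yl)-5-(triethylsilyloxy)cyclopent-1-ene-1-carbonyl chloride | ClC(=O)C1=C(C)[C@H](O[Si](C)(C)C(C)(C)C)C[C@@]1(O[Si](CC)(CC)CC)C(C)C
F10 | step 6 | potassium analogue of acylchromate 11 | [K+].[O-]C(=[Cr](=C=O)(=C=O)(=C=O)(=C=O)=C=O)C1=C(C)[C@H](O[Si](C)(C)C(C)(C)C)C[C@@]1(O[Si](CC)(CC)CC)C(C)C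
F11 | step 11 | 2-(tert-butyldimethylsilyloxy)-4-hydroxy-1,8-dimethyl-4-(propan-2-yl)bicyclo[5.3.0]dec-8-en-6-one (trans-fused) | O=C1CC(C)=CC[C@@]2(C)[C@H](O[Si](C)(C)C(C)(C)C)C[C@@](O)(C(C)C)[C@H]12
F12 | step 11 | 2-(tert-butyldimethylsilyloxy)-1,8-dimethyl-4-(propan-2-yl)bicyclo[5.3.0]dec-8-ene-4,6-diol (C6 hydroxyl on the upper face) | O[C@H]1CC(C)=CC[C@@]2(C)[C@H](O[Si](C)(C)C(C)(C)C)C[C@@](O)(C(C)C)[C@H]12
F13 | step 11 | C6 angelate of F12 | C/C=C(/C)C(=O)O[C@H]1CC(C)=CC[C@@]2(C)[C@H](O[Si](C)(C)C(C)(C)C)C[C@@](O)(C(C)C)[C@H]12
F14 | step 11 | C6 angelate with free lower-face C2 hydroxyl | C/C=C(/C)C(=O)O[C@H]1CC(C)=CC[C@@]2(C)[C@H](O)C[C@@](O)(C(C)C)[C@H]12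
F15 | step 11 | C6 angelate with C2 ketone | C/C=C(/C)C(=O)O[C@H]1CC(C)=CC[C@@]2(C)C(=O)C[C@@](O)(C(C)C)[C@H]12
F16 | step 11 | C6 angelate with upper-face C2 hydroxyl (6-mono-angelate of 19) | C/C=C(/C)C(=O)O[C@H]1CC(C)=CC[C@@]2(C)[C@@H](O)C[C@@](O)(C(C)C)[C@H]12
F17 | step 12 | 2,6-bis{2-[bis(2,2,2-trifluoroethoxy)phosphoryl]propanoate} of 19 (mixture at the phosphonate α-carbons) | CC(C(=O)O[C@H]1CC(C)=CC[C@@]2(C)[C@@H](OC(=O)C(C)P(=O)(OCC(F)(F)F)OCC(F)(F)F)C[C@@](O)(C(C)C)[C@H]12)P(=O)(OCC(F)(F)F)OCC(F)(F)F
A1 | alternative 1 | 3,6-dimethylcyclohepta-2,5-dien-1-one | O=C1C=C(C)CC=C(C)C1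
A2 | alternative 1 | isobutyraldehyde | CC(C)C=O
A3 | alternative 1 | 3-ethenyl-2-(1-hydroxy-2-methylpropyl)-3,6-dimethylcyclohept-5-en-1-one | O=C1CC(C)=CC[C@@](C)(C=C)[C@@H]1[C@H](O)C(C)C
A4 | alternative 2 | (R)-4-(tert-butyldimethylsilyloxy)-2-methylcyclopent-2-en-1-one | O=C1C(C)=C[C@H](O[Si](C)(C)C(C)(C)C)C1
A5 | alternative 2 | 2-lithio-1,3-dithiane | [Li]C1SCCCS1
A6 | alternative 2 | 1-({[(2Z)-4-bromo-2-methylbut-2-en-1-yl]oxy}methyl)-4-methoxybenzene | BrC/C=C(C)\COCc1ccc(OC)cc1
A7 | alternative 2 | 2-methylcyclopentanone carrying the C6 dithiane and the C10–C7 allylic chain | O=C1C[C@@H](O[Si](C)(C)C(C)(C)C)[C@H](C2SCCCS2)[C@@]1(C)C/C=C(C)\COCc1ccc(OC)cc1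
A8 | alternative 3 | (S)-terpinen-4-ol (enantiomer assumed for the mapping in which the ring CH2 next to the alkene carbon becomes C5) | CC1=CC[C@](O)(C(C)C)CC1
A9 | alternative 3 | 6-allyl-2-diazo-6-methyl-3-(propan-2-yl)-5-(tert-butyldimethylsilyloxy)-3-(triethylsilyloxy)cyclohexan-1-one | C=CC[C@@]1(C)[C@H](O[Si](C)(C)C(C)(C)C)C[C@@](O[Si](CC)(CC)CC)(C(C)C)C(=[N+]=[N-])C1=O
A10 | alternative 3 | methyl 2-allyl-2-methyl-5-(propan-2-yl)-3-(tert-butyldimethylsilyloxy)-5-(triethylsilyloxy)cyclopentane-1-carboxylate | C=CC[C@@]1(C)[C@H](O[Si](C)(C)C(C)(C)C)C[C@@](O[Si](CC)(CC)CC)(C(C)C)[C@@H]1C(=O)OC
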